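The pyranone ring is cut at C2–C3 and C4–C4a, leaving a two-carbon C3–C4 unit and an aryl oxocarbenium ion in which O1=C2 is conjugated with C8a=C4a of ring A, a cationic 2-oxadiene. In the key step this ion, released from a mixed pivaloyloxy aryl acetal under a chiral Brønsted acid, takes up ethoxyacetylene in a stepwise [4+2] annulation (oxa-Povarov type): the alkyne terminus bonds to C2 under control of the chiral counteranion, and the resulting ketenium carbon is captured by the electron-rich C4a. Hydrolysis of the enol ether gives the flavanone. Bromine atoms hold the two prenyl positions until a late double Stille coupling.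

Key step: step 6

Assumption: the sense of induction of the chiral acid in step 6 cannot be taken from precedent; the enantiomer that leaves the Si face of C2 open is to be chosen by trial.
Abbreviations: TBS = tert-butyldimethylsilyl; Piv = pivaloyl.

Step 1
Reactants: 1 3-bromo-4,5-dihydroxybenzaldehyde
Product: 2 3-bromo-4,5-bis(tert-butyldimethylsilyloxy)benzaldehyde
Conditions: TBSCl (2.5 equiv), imidazole (5 equiv), DMF, rt
Reagents that add atoms: tert-butyldimethylsilyl chloride, CC(C)(C)[Si](C)(C)Cl
Why: Imidazole-mediated silyl ether formation should protect both catechol oxygens, and neither the aldehyde nor the aryl bromide reacts.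

Step 2
Reactants: 2 3-bromo-4,5-bis(tert-butyldimethylsilyloxy)benzaldehyde
Product: 3 rac-[3-bromo-4,5-bis(tert-butyldimethylsilyloxy)phenyl](chloro)methyl pivalate
Conditions: PivCl (1.2 equiv), ZnCl2 (2 mol%), CH2Cl2, 0 °C to rt; volatiles removed, used crude
Reagents that add atoms: pivaloyl chloride, CC(C)(C)C(=O)Cl
Why: ZnCl2-catalysed addition of an acyl chloride across an aldehyde C=O is the standard entry to α-chloroalkyl esters, and the hindered pivaloyl group should later suppress acyl transfer.

Step 3
Reactants: 4 phloroglucinol (benzene-1,3,5-triol)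
Product: 5 3,5-bis(tert-butyldimethylsilyloxy)phenol
Conditions: TBSCl (2.0 equiv), imidazole (4 equiv), DMF, 0 °C to rt; chromatography
Reagents that add atoms: tert-butyldimethylsilyl chloride, CC(C)(C)[Si](C)(C)Cl
Why: Statistical silylation of three equivalent hydroxyls can give only one bis-silyl ether, which should be separable from the mono- and tris-silyl ethers.

Step 4
Reactants: 5 3,5-bis(tert-butyldimethylsilyloxy)phenol
Product: 6 2-bromo-3,5-bis(tert-butyldimethylsilyloxy)phenol
Conditions: NBS (1.0 equiv), i-Pr2NH (10 mol%), CH2Cl2, −78 to 0 °C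
Reagents that add atoms: N-bromosuccinimide, O=C1CCC(=O)N1Br
Why: Amine-assisted electrophilic aromatic bromination should go ortho to the free hydroxyl, because the para carbon lies between two bulky silyloxy groups.

Step 5
Reactants: 6 2-bromo-3,5-bis(tert-butyldimethylsilyloxy)phenol; 3 rac-[3-bromo-4,5-bis(tert-butyldimethylsilyloxy)phenyl](chloro)methyl pivalate
Product: 7 rac-[3-bromo-4,5-bis(tert-butyldimethylsilyloxy)phenyl][2-bromo-3,5-bis(tert-butyldimethylsilyloxy)phenoxy]methyl pivalate
Conditions: i-Pr2NEt (1.5 equiv), CH2Cl2, 0 °C to rt; Et3N-deactivated silica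
Reagents that add atoms: none
Why: O-alkylation of a phenol by an α-chloroalkyl ester (acyloxyalkyl ether formation, as with chloromethyl pivalate) should proceed at oxygen through the hard, oxocarbenium-like electrophile, and the weak amine base avoids silyl scrambling.

Step 6
Reactants: 7 rac-[3-bromo-4,5-bis(tert-butyldimethylsilyloxy)phenyl][2-bromo-3,5-bis(tert-butyldimethylsilyloxy)phenoxy]methyl pivalate; 8 ethoxyacetylene
Product: 10 (S)-8-bromo-2-[3-bromo-4,5-bis(tert-butyldimethylsilyloxy)phenyl]-5,7-bis(tert-butyldimethylsilyloxy)chroman-4-one, via 4-ethoxy-2H-chromene enol ether 9 (not isolated)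
Conditions: 3,3'-bis(2,4,6-triisopropylphenyl)-1,1'-binaphthyl-2,2'-diyl N-triflylphosphoramide (10 mol%, a single enantiomer chosen for (S)-10), 8 (3 equiv, slow addition), 4 Å MS, toluene, −60 °C; then 0.5 M HCl, THF, 0 °C
Reagents that add atoms: water, O
Why: Proposed new method: the acid protonates the pivalate carbonyl of 7 and pivalic acid leaves (the acyloxy group is the better leaving group and the poorer donor, so the aryloxy oxygen stays), giving the aryl oxocarbenium ion O1=C2 paired with the chiral phosphoramide anion; the nucleophilic CH terminus of 8 adds to C2 (C3–C2 bond), the ethoxyketenium carbon C4 so formed is attacked by C4a of ring A (C4–C4a bond), loss of the arene proton returns the acid, and aqueous acid then cleaves enol ether 9 to the ketone. The closest known reaction types are the Lewis-acid-promoted oxa-Povarov reaction of aryl oxocarbenium ions with alkenes, the Povarov annulation of N-aryl imines with ynamides and chiral-counteranion-controlled additions to oxocarbenium ions. The pyran ring closes as a six-membered ring by Friedel–Crafts capture of the digonal ketenium carbon (6-exo-dig with respect to its C4=O bond, with C3=C4 becoming endocyclic), and the vacant orbital at C4 lies in the plane that holds C2, so the O1–C8a tether should reach it without strain. The C2 stereocentre is set in the first C–C bond formation, where the confined anion is expected to leave the Si face of the planar C2 open to the alkyne, giving 2S, and it is not touched afterwards. The step needs closure at C4a and not at the bromine-bearing ortho carbon C8 or on a second molecule: C4a is the only unsubstituted ortho position, it is ortho or para to three oxygen donors, ipso attack at C8 should be reversible, and the bulky silyl ethers shield the remaining ring positions. Excess 8 is used because part of it is expected to be lost to acid-promoted addition of pivalic acid.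

Step 7
Reactants: 10 (S)-8-bromo-2-[3-bromo-4,5-bis(tert-butyldimethylsilyloxy)phenyl]-5,7-bis(tert-butyldimethylsilyloxy)chroman-4-one; 11 tributyl(3-methylbut-2-en-1-yl)stannane
Product: 12 (S)-5,7-bis(tert-butyldimethylsilyloxy)-2-[3,4-bis(tert-butyldimethylsilyloxy)-5-(3-methylbut-2-en-1-yl)phenyl]-8-(3-methylbut-2-en-1-yl)chroman-4-one
Conditions: 11 (3 equiv), Pd(P(t-Bu)3)2 (10 mol%), toluene, 90 °C
Reagents that add atoms: none
Why: Double Stille coupling under neutral conditions should replace both aryl bromides by linear prenyl groups (reductive elimination at the less hindered CH2 terminus) without enolising the ketone or opening the pyranone ring, so C2 keeps its configuration.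

Step 8
Reactants: 12 (S)-5,7-bis(tert-butyldimethylsilyloxy)-2-[3,4-bis(tert-butyldimethylsilyloxy)-5-(3-methylbut-2-en-1-yl)phenyl]-8-(3-methylbut-2-en-1-yl)chroman-4-one
Product: 13 (2S)-5,7-dihydroxy-2-[3,4-dihydroxy-5-(3-methylbut-2-en-1-yl)phenyl]-8-(3-methylbut-2-en-1-yl)chroman-4-one (target)
Conditions: Bu4NF (4.4 equiv), AcOH (4.4 equiv), THF, 0 °C
Reagents that add atoms: none
Why: Fluoride-induced cleavage of the four aryl silyl ethers, buffered with acetic acid, should free the phenols without the base-induced ring opening to the chalcone that would racemise C2, and the prenyl groups are inert to it.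

Compound list
1 | 3-bromo-4,5-dihydroxybenzaldehyde | O=Cc1cc(O)c(O)c(Br)c1 | starting material
2 | 3-bromo-4,5-bis(tert-butyldimethylsilyloxy)benzaldehyde | O=Cc1cc(O[Si](C)(C)C(C)(C)C)c(O[Si](C)(C)C(C)(C)C)c(Br)c1 | intermediate
3 | rac-[3-bromo-4,5-bis(tert-butyldimethylsilyloxy)phenyl](chloro)methyl pivalate | CC(C)(C)C(=O)OC(Cl)c1cc(O[Si](C)(C)C(C)(C)C)c(O[Si](C)(C)C(C)(C)C)c(Br)c1 | intermediate
4 | phloroglucinol (benzene-1,3,5-triol) | Oc1cc(O)cc(O)c1 | starting material
5 | 3,5-bis(tert-butyldimethylsilyloxy)phenol | Oc1cc(O[Si](C)(C)C(C)(C)C)cc(O[Si](C)(C)C(C)(C)C)c1 | intermediate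
6 | 2-bromo-3,5-bis(tert-butyldimethylsilyloxy)phenol | Oc1cc(O[Si](C)(C)C(C)(C)C)cc(O[Si](C)(C)C(C)(C)C)c1Br | intermediate
7 | rac-[3-bromo-4,5-bis(tert-butyldimethylsilyloxy)phenyl][2-bromo-3,5-bis(tert-butyldimethylsilyloxy)phenoxy]methyl pivalate | CC(C)(C)C(=O)OC(Oc1cc(O[Si](C)(C)C(C)(C)C)cc(O[Si](C)(C)C(C)(C)C)c1Br)c1cc(O[Si](C)(C)C(C)(C)C)c(O[Si](C)(C)C(C)(C)C)c(Br)c1 | intermediate
8 | ethoxyacetylene (ethoxyethyne) | C#COCC | starting material
9 | (S)-8-bromo-2-[3-bromo-4,5-bis(tert-butyldimethylsilyloxy)phenyl]-4-ethoxy-5,7-bis(tert-butyldimethylsilyloxy)-2H-chromene | Brc1cc([C@@H]2C=C(OCC)c3c(O[Si](C)(C)C(C)(C)C)cc(O[Si](C)(C)C(C)(C)C)c(Br)c3O2)cc(O[Si](C)(C)C(C)(C)C)c1O[Si](C)(C)C(C)(C)C | intermediate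
10 | (S)-8-bromo-2-[3-bromo-4,5-bis(tert-butyldimethylsilyloxy)phenyl]-5,7-bis(tert-butyldimethylsilyloxy)chroman-4-one | Brc1cc([C@@H]2CC(=O)c3c(O[Si](C)(C)C(C)(C)C)cc(O[Si](C)(C)C(C)(C)C)c(Br)c3O2)cc(O[Si](C)(C)C(C)(C)C)c1O[Si](C)(C)C(C)(C)C | intermediate
11 | tributyl(3-methylbut-2-en-1-yl)stannane | CCCC[Sn](CCCC)(CCCC)CC=C(C)C | starting material
12 | (S)-5,7-bis(tert-butyldimethylsilyloxy)-2-[3,4-bis(tert-butyldimethylsilyloxy)-5-(3-methylbut-2-en-1-yl)phenyl]-8-(3-methylbut-2-en-1-yl)chroman-4-one | CC(C)=CCc1cc([C@@H]2CC(=O)c3c(O[Si](C)(C)C(C)(C)C)cc(O[Si](C)(C)C(C)(C)C)c(CC=C(C)C)c3O2)cc(O[Si](C)(C)C(C)(C)C)c1O[Si](C)(C)C(C)(C)C | intermediate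
13 | (2S)-5,7-dihydroxy-2-[3,4-dihydroxy-5-(3-methylbut-2-en-1-yl)phenyl]-8-(3-methylbut-2-en-1-yl)chroman-4-one | CC(C)=CCc1cc([C@@H]2CC(=O)c3c(O)cc(O)c(CC=C(C)C)c3O2)cc(O)c1O | target

Total steps: 8. Longest linear sequence: 6 steps (steps 3, 4, 5, 6, 7, 8 from 4; the branch from 1 through steps 1, 2, 5, 6, 7, 8 is equally long).

Steps most likely to fail

Step 6 (proposed new method). What may go wrong: weak facial discrimination of the acyclic ion pair by the anion, attack of O1 on the ketenium followed by ring opening to a cinnamate, or consumption of the alkyne by the acid before annulation. The fallback uses known chemistry, sets out from 2 and 6 and returns at 10. Roskamp homologation of 2 with ethyl diazoacetate (NbCl5 cat., CH2Cl2, rt) should give ethyl 3-[3-bromo-4,5-bis(tert-butyldimethylsilyloxy)phenyl]-3-oxopropanoate F1. Asymmetric transfer hydrogenation (RuCl(p-cymene)[(R,R)-TsDPEN], HCO2H/Et3N) should give ethyl (R)-3-[3-bromo-4,5-bis(tert-butyldimethylsilyloxy)phenyl]-3-hydroxypropanoate F2. Mitsunobu etherification with 6 (PPh3, DIAD, toluene, 0 °C) should invert the carbinol centre and give the (S)-aryl ether ester F3. Me3SnOH (1,2-dichloroethane, 70 °C) should free the (S)-3-aryloxy acid F4 without touching the silyl ethers. (CF3CO)2O (CH2Cl2, 0 °C) should then close the pyranone ring by intramolecular Friedel–Crafts acylation at C4a to give 10.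

Step 5. What may go wrong: ionisation or hydrolysis of the acid-labile acylal during isolation, or acyl transfer from 3 to the phenol in place of alkylation. The fallback sets out from 2 and 6 and returns at 10 with a benzotriazole N,O-acetal as the oxocarbenium precursor. Condensation of 2 with 1H-benzotriazole and SOCl2 (toluene, rt) should give rac-1-{[3-bromo-4,5-bis(tert-butyldimethylsilyloxy)phenyl](chloro)methyl}-1H-benzotriazole F5. Displacement of chloride by 6 (i-Pr2NEt, CH2Cl2) should give rac-1-{[3-bromo-4,5-bis(tert-butyldimethylsilyloxy)phenyl][2-bromo-3,5-bis(tert-butyldimethylsilyloxy)phenoxy]methyl}-1H-benzotriazole F6, which carries no acyl group and should tolerate chromatography. Under the conditions of step 6 it should lose benzotriazole in place of pivalic acid and give 10.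

Step 7. What may go wrong: transfer of the prenyl group through its tertiary terminus (reverse prenylation) or slow transmetalation of the bulky allylic stannane at the hindered C8–Br bond. The fallback sets out from 10 and returns at 12. Stille coupling with allyltributylstannane (Pd(P(t-Bu)3)2, toluene, 90 °C), which is smaller and raises no regiochemical question, should give (S)-8-allyl-2-[3-allyl-4,5-bis(tert-butyldimethylsilyloxy)phenyl]-5,7-bis(tert-butyldimethylsilyloxy)chroman-4-one F7. Double cross-metathesis with 2-methyl-2-butene (second-generation Grubbs catalyst RuCl2(=CHPh)(PCy3)(H2IMes), CH2Cl2, 40 °C) should convert both allyl groups into prenyl groups and give 12.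

Further compounds
F1 | step 6 | ethyl 3-[3-bromo-4,5-bis(tert-butyldimethylsilyloxy)phenyl]-3-oxopropanoate | CCOC(=O)CC(=O)c1cc(O[Si](C)(C)C(C)(C)C)c(O[Si](C)(C)C(C)(C)C)c(Br)c1
F2 | step 6 | ethyl (R)-3-[3-bromo-4,5-bis(tert-butyldimethylsilyloxy)phenyl]-3-hydroxypropanoate | CCOC(=O)C[C@@H](O)c1cc(O[Si](C)(C)C(C)(C)C)c(O[Si](C)(C)C(C)(C)C)c(Br)c1
F3 | step 6 | ethyl (S)-3-[3-bromo-4,5-bis(tert-butyldimethylsilyloxy)phenyl]-3-[2-bromo-3,5-bis(tert-butyldimethylsilyloxy)phenoxy]propanoate | CCOC(=O)C[C@H](Oc1cc(O[Si](C)(C)C(C)(C)C)cc(O[Si](C)(C)C(C)(C)C)c1Br)c1cc(O[Si](C)(C)C(C)(C)C)c(O[Si](C)(C)C(C)(C)C)c(Br)c1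
F4 | step 6 | (S)-3-[3-bromo-4,5-bis(tert-butyldimethylsilyloxy)phenyl]-3-[2-bromo-3,5-bis(tert-butyldimethylsilyloxy)phenoxy]propanoic acid | OC(=O)C[C@H](Oc1cc(O[Si](C)(C)C(C)(C)C)cc(O[Si](C)(C)C(C)(C)C)c1Br)c1cc(O[Si](C)(C)C(C)(C)C)c(O[Si](C)(C)C(C)(C)C)c(Br)c1
F5 | step 5 | rac-1-{[3-bromo-4,5-bis(tert-butyldimethylsilyloxy)phenyl](chloro)methyl}-1H-benzotriazole | ClC(c1cc(O[Si](C)(C)C(C)(C)C)c(O[Si](C)(C)C(C)(C)C)c(Br)c1)n1nnc2ccccc12
F6 | step 5 | rac-1-{[3-bromo-4,5-bis(tert-butyldimethylsilyloxy)phenyl][2-bromo-3,5-bis(tert-butyldimethylsilyloxy)phenoxy]methyl}-1H-benzotriazole | Brc1c(OC(c2cc(O[Si](C)(C)C(C)(C)C)c(O[Si](C)(C)C(C)(C)C)c(Br)c2)n2nnc3ccccc23)cc(O[Si](C)(C)C(C)(C)C)cc1O[Si](C)(C)C(C)(C)C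
F7 | step 7 | (S)-8-allyl-2-[3-allyl-4,5-bis(tert-butyldimethylsilyloxy)phenyl]-5,7-bis(tert-butyldimethylsilyloxy)chroman-4-one | C=CCc1cc([C@@H]2CC(=O)c3c(O[Si](C)(C)C(C)(C)C)cc(O[Si](C)(C)C(C)(C)C)c(CC=C)c3O2)cc(O[Si](C)(C)C(C)(C)C)c1O[Si](C)(C)C(C)(C)C
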